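I begin with the easy step. At 4.00 h the two runs read 0% and 0.7% of isomer, and at 30.0 h they average 4.40%. That late climb suggests to me that a fixed fraction of the target present turns into isomer each hour.

| flask | starting material | catalyst | remark | time |
|---|---|---|---|---|
| north-west | 0.14 M | 1 mM | run made earlier |  |
| south-east | 0.22 M | 1 mM | run made earlier |  |
| flask | 0.10 M | 1.0 mM |  | 25 h |

| run | time / h | isomer of the product / % | target / % |
|---|---|---|---|
| north-west | 4.00 | 0 | 11.1 |
| north-west | 8.00 | 0.6 | 19.4 |
| north-west | 12.0 | 0 | 27.0 |
| north-west | 15.0 | 0.6 | 29.2 |
| north-west | 20.0 | 3.2 | 36.4 |
| north-west | 25.0 | 2.1 | 41.3 |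
| north-west | 30.0 | 4.3 | 42.4 |
| south-east | 4.00 | 0.7 | 11.4 |
| south-east | 8.00 | 0.9 | 21.3 |
| south-east | 12.0 | 1.5 | 27.5 |
| south-east | 15.0 | 3.0 | 31.6 |
| south-east | 20.0 | 2.7 | 36.1 |
| south-east | 25.0 | 1.6 | 40.1 |
| south-east | 30.0 | 4.5 | 44.3 |

(scatter of a reading: 1 percentage point)

- a reading or a percentage of target counts all its forms, free or not

- share of isomer of the product in isomer of the product plus target at 40 min
- share of isomer of the product in isomer of the product plus target at 25 h
- which of isomer of the product and target there is more of at 25 h

The runs differ in starting material but not in catalyst, and at 25.0 h they read 41.3% and 40.1% of target, so I expect the flask to follow the same curve in percent.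

Isomer made is that fraction times the area under the target curve, and the area is a shape factor times the latest target times the time. The shape factor is 0.5 for a straight rise and 1 for target standing full from the start, and these are my bounds.

Target averages 43.4% at 30.0 h and 30.4% at 15.0 h. Weighting the middle reading 4 to 1 against the last gives a read shape factor of 0.634, which I freeze. Dividing then gives, as a reading with the scatter of the runs, 0.00533 h⁻¹, the isomer clock: the fraction of target turned into isomer per hour at 1.0 mM of catalyst, a pseudo-first-order constant.

Isomer per target is clock times shape times time. With this clock I reckon the share in the flask at 25 h as 6.25% from below and 11.8% from above, and my own figure with the read shape is 7.80%. The upper bound is less than even shares, so I expect target to lead in the flask. At 40 min I take the rise in the flask as straight and reckon 0.178%.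

The forecast says 0.3%, 7% and target, on this ground: “Isomer is near zero early and grows with a lag, which suggests it forms from target”. Its late share lies inside my bracket, below my own figure, and its early share is above mine.

The flask gives 0.195% and 8.10%, with 41.5% of target against 3.66% of isomer.

    starting material + catalyst ⇌ target + catalyst, rate k1*[starting material]*[catalyst] forward; the back reaction follows from the equilibrium constant (K = 7.50, k = 0.510 M⁻¹ min⁻¹)
    target + catalyst ⇌ isomer of the product + catalyst, rate k2*[catalyst]*[target] forward; the back reaction follows from the equilibrium constant (K = 3.90, k = 0.0970 M⁻¹ min⁻¹)
    crystals ⇌ target, rate k3*(cs3 - [target]) while solid is left; crystals form when [target] > cs3 (solubility = 0.0930 M, k = 0.0910 min⁻¹)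
    starting material ⇌ dormant form (K = 1.70, k = 2.10 × 10⁻⁴ min⁻¹)

The forward half-life of target passing into isomer is 120 h, long against the 25 h of the flask. The isomer step in the scheme runs in proportion to catalyst, so I scale the clock by catalyst for the neighbour flask with 0.0017 M and keep the frozen shape. That reckons a share of 12.6% at 25 h, and the neighbour flask stands at 14.1%.

The runs come from a simulation on assumed constants, noise included.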